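## Retrosynthetic overview
1. Both rings are opened at once. The lactone C=O (C12) and the ring ketone (C2) are each taken out as CO, by cutting C11–C12/C12–O6 and C1–C2/C2–C3. This gives an acyclic vinyl iodide / free C6-OH / allylstannane / bis(allylic acetate). In the forward direction the γ-lactone closes first and the ten-membered ring second, in the same flask.
2. The seco compound is cut at C8–C9 into an α-(1-iodovinyl)-β-silyloxy aldehyde and 2-methylenepropane-1,3-diylbis(stannane). This catalyst-controlled allylation sets C8.
3. The aldehyde is cut at C6–C7: an auxiliary-controlled syn aldol of a 3-iodobut-3-enoyl imide with the symmetrical enal OHC–CH=C(CH2OAc)2. This sets C6 and C7.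
4. Building blocks: dihydroxyacetone, Ph3P=CHCHO, but-3-ynoic acid, a phenylalanine-derived thiazolidinethione, methallyl dichloride and 2 CO.

Assumption: germacrane numbering is used throughout, and 1,3-dihydroxyacetone is bought as its dimer but written as the monomer.
- C2 is the ring ketone and C4=C5 is the ring alkene.
- C6 is the O-lactone carbon, C7 is the adjacent ring carbon, and C8 carries the OAc.
- C10 carries the exocyclic methylene C14.
- C11/C12/C13 form the acrylate unit, and C15 is the CH2OAc on C4.

## Route

Step 1
Reactants: 1 1,3-dihydroxyacetone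
Product: 2 1,3-diacetoxyacetone (2-oxopropane-1,3-diyl diacetate)
Conditions: Ac2O (2.5 equiv), pyridine, 0 °C → rt
Reagents that add atoms: acetic anhydride, CC(=O)OC(C)=O
Why: Simple O-acetylation of both primary hydroxyls (the dimer cracks in pyridine); one acetate ends as the C15 acetate, the other is the leaving group of step 11, and no stereocentre is involved.

Step 2
Reactants: 2 1,3-diacetoxyacetone; 3 (triphenylphosphoranylidene)acetaldehyde
Product: 4 4-acetoxy-3-(acetoxymethyl)but-2-enal
Conditions: PhMe, 80 °C (2 in slight excess)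
Reagents that add atoms: none
Why: Wittig olefination of an activated α,α'-dioxygenated ketone with a stabilised ylide; the two substituents on the new alkene carbon are identical, so there is no E/Z question.

Step 3
Reactants: 5 but-3-ynoic acid
Product: 6 3-iodobut-3-enoic acid
Conditions: 57% aq HI, 0 °C → rt
Reagents that add atoms: hydrogen iodide, I
Why: Markovnikov hydroiodination of a terminal alkyne gives the 1,1-disubstituted vinyl iodide (future C11/C13).

Step 4
Reactants: 6 3-iodobut-3-enoic acid; 7 4-benzyl-1,3-thiazolidine-2-thione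
Product: 8 4-benzyl-3-(3-iodobut-3-enoyl)-1,3-thiazolidine-2-thione
Conditions: DCC, DMAP (5 mol %), CH2Cl2, 0 °C
Reagents that add atoms: none
Why: Steglich-type N-acylation under near-neutral cold conditions, so the β,γ-alkene does not move into conjugation.

Step 5
Reactants: 8 4-benzyl-3-(3-iodobut-3-enoyl)-1,3-thiazolidine-2-thione; 4 4-acetoxy-3-(acetoxymethyl)but-2-enal
Product: 10 4-benzyl-3-[(2S,3R)-6-acetoxy-5-(acetoxymethyl)-3-hydroxy-2-(1-iodovinyl)hex-4-enoyl]-1,3-thiazolidine-2-thione, via titanium dienolate 9 (not isolated)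
Conditions: TiCl4 (1.05 equiv), iPr2NEt (1.1 equiv), NMP (1 equiv), CH2Cl2, −78 °C; then 4, −78 °C; aq NH4Cl
Reagents that add atoms: none
Why: Crimmins syn-selective titanium aldol, in which the (Z)-dienolate reacts at its α-carbon through a Zimmerman–Traxler chair and the auxiliary, in the enantiomer that leads to the 2S,3R series, fixes C6 (R) and C7 with O6 and the iodovinyl group syn (this becomes the trans lactone); the covalent planar Ti dienolate keeps C–I orthogonal to the π-system, which holds back loss of iodide at −78 °C.

Step 6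
Reactants: 10 syn-aldol adduct
Product: 11 C6-O-triethylsilyl ether of 10
Conditions: TESOTf, 2,6-lutidine, CH2Cl2, −78 → 0 °C
Reagents that add atoms: triethylsilyl triflate, CC[Si](CC)(CC)OS(=O)(=O)C(F)(F)F
Why: Standard silylation that blocks O6 so only O8 is acetylated later; imidazole is avoided because it would displace the auxiliary.

Step 7
Reactants: 11 C6-O-TES imide
Product: 12 (2S,3R)-6-acetoxy-5-(acetoxymethyl)-2-(1-iodovinyl)-3-(triethylsilyloxy)hex-4-enal
Conditions: LiAlH(OtBu)3 (1.2 equiv), THF, −78 → −20 °C; Rochelle salt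
Reagents that add atoms: none
Why: Partial hydride reduction of the strongly activated N-acylthiazolidinethione to the aldehyde; LiAlH(OtBu)3 leaves acetates, the vinyl iodide and the TES ether alone, and the cold neutral work-up preserves C7.

Step 8
Reactants: 13 3-chloro-2-(chloromethyl)prop-1-ene
Product: 14 2-methylenepropane-1,3-diylbis(tributylstannane)
Conditions: Bu3SnH, LDA, THF, 0 °C; then 13, −78 °C → rt
Reagents that add atoms: tributyltin hydride, CCCC[SnH](CCCC)CCCC
Why: Double SN2 displacement of the allylic chlorides by Bu3SnLi gives the bifunctional C9/C10/C14/C1 unit.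

Step 9
Reactants: 12 iodovinyl aldehyde; 14 bis(stannane) (2 equiv)
Product: 16 (6R,7R,8S)-seco triacetate carrying C6-OTES and C11 vinyl iodide and C1 allylstannane, via stannyl ether 15 (not isolated)
Conditions: (S)-BINOL (20 mol %), Ti(OiPr)4 (10 mol %), 4 Å MS, CH2Cl2, −20 °C; then Ac2O, DMAP (cat.), 0 °C
Reagents that add atoms: acetic anhydride, CC(=O)OC(C)=O
Why: Keck catalytic asymmetric allylation, in which one arm of 14 is transferred (SE2') and the (S)-BINOL–Ti Lewis acid directs attack to the aldehyde face that gives 8S (O8 syn to the iodovinyl group); the primary product is the O–SnBu3 ether, which Ac2O converts directly to the C8 acetate while the second allylstannane arm survives.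

Step 10
Reactants: 16 TES-protected seco triacetate
Product: 17 (6R,7S,8S)-seco alcohol with free C6-OH
Conditions: PPTS (10 mol %), MeOH/CH2Cl2 1:1, 0 °C
Reagents that add atoms: none
Why: Mild acid-catalysed methanolysis of the labile TES ether; PPTS is too weak to protodestannylate the allylstannane quickly or to move acetyl groups, and no stereocentre is touched.

Step 11
Reactants: 17 seco alcohol
Product: 19 (6R,7R,8S)-8,15-diacetoxy-2-oxogermacra-4,10(14),11(13)-trien-12,6-olide (CNP0183179.1; C3 and C6 trans on C4=C5), via monocyclic lactone stannane 18 (not isolated)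
Conditions: Pd2(dba)3·CHCl3 (10 mol %), P(2-furyl)3 (40 mol %), LiCl (3 equiv), K2CO3 (2 equiv), CO (3 atm), THF (1 mM), 50 °C
Reagents that add atoms: carbon monoxide, [C-]#[O+]
Why: Proposed new method: one Pd(0)/CO system runs two known carbonylations in sequence on one substrate: (i) the fastest oxidative addition is at the C(sp2)–I bond, and CO insertion followed by 5-exo capture of the acyl-Pd by the free C6-OH gives the trans α-methylene-γ-lactone 18 without touching C6 or C7; (ii) Pd(0) then ionises one of the two primary allylic acetates, LiCl converts it to the π-allyl-Pd chloride, the preferred syn π-allyl (C6 cis to CH2OAc) inserts CO at its CH2 terminus, and intramolecular allyl transfer from tin (SE2', degenerate for this 2-substituted allyl unit) followed by reductive elimination gives the diallyl ketone and so closes the ten-membered ring with C3 and C6 trans; direct allyl–allyl coupling would need a nine-membered ring and is suppressed under CO; the closest known reaction types are the carbonylative Stille coupling of allyl halides with allylstannanes to diallyl ketones, carbonylative Stille macrocyclisation, and the Pd-catalysed carbonylation of vinyl-halide alcohols to α-methylene lactones; no stereocentre is formed and the near-neutral medium keeps the doubly β,γ-unsaturated ketone unconjugated.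

## Compound list
1 | 1,3-dihydroxyacetone | OCC(=O)CO | starting material
2 | 1,3-diacetoxyacetone | CC(=O)OCC(=O)COC(C)=O | intermediate
3 | (triphenylphosphoranylidene)acetaldehyde | O=CC=P(c1ccccc1)(c1ccccc1)c1ccccc1 | starting material
4 | 4-acetoxy-3-(acetoxymethyl)but-2-enal | CC(=O)OCC(=CC=O)COC(C)=O | intermediate
5 | but-3-ynoic acid | C#CCC(=O)O | starting material
6 | 3-iodobut-3-enoic acid | C=C(I)CC(=O)O | intermediate
7 | 4-benzyl-1,3-thiazolidine-2-thione (enantiopure; auxiliary stereochemistry not shown here or in 8–11, F1 and F7) | S=C1NC(Cc2ccccc2)CS1 | starting material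
8 | 4-benzyl-3-(3-iodobut-3-enoyl)-1,3-thiazolidine-2-thione | C=C(I)CC(=O)N1C(Cc2ccccc2)CSC1=S | intermediate
9 | trichlorotitanium (Z)-dienolate of 8 | C=C(I)/C=C(\O[Ti](Cl)(Cl)Cl)N1C(Cc2ccccc2)CSC1=S | intermediate
10 | syn-aldol adduct (2S,3R in the acyl chain) | CC(=O)OCC(COC(C)=O)=C[C@@H](O)[C@H](C(I)=C)C(=O)N1C(Cc2ccccc2)CSC1=S | intermediate
11 | C6-O-TES ether of 10 | CC(=O)OCC(COC(C)=O)=C[C@@H](O[Si](CC)(CC)CC)[C@H](C(I)=C)C(=O)N1C(Cc2ccccc2)CSC1=S | intermediate
12 | (2S,3R)-6-acetoxy-5-(acetoxymethyl)-2-(1-iodovinyl)-3-(triethylsilyloxy)hex-4-enal | CC(=O)OCC(COC(C)=O)=C[C@@H](O[Si](CC)(CC)CC)[C@H](C(I)=C)C=O | intermediate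
13 | 3-chloro-2-(chloromethyl)prop-1-ene | C=C(CCl)CCl | starting material
14 | 2-methylenepropane-1,3-diylbis(tributylstannane) | C=C(C[Sn](CCCC)(CCCC)CCCC)C[Sn](CCCC)(CCCC)CCCC | intermediate
15 | C8-O-tributylstannyl ether (6R,7S,8S) | CC(=O)OCC(COC(C)=O)=C[C@@H](O[Si](CC)(CC)CC)[C@H](C(I)=C)[C@@H](O[Sn](CCCC)(CCCC)CCCC)CC(=C)C[Sn](CCCC)(CCCC)CCCC | intermediate
16 | TES-protected seco triacetate (6R,7R,8S) | CC(=O)OCC(COC(C)=O)=C[C@@H](O[Si](CC)(CC)CC)[C@H](C(I)=C)[C@@H](OC(C)=O)CC(=C)C[Sn](CCCC)(CCCC)CCCC | intermediate
17 | seco alcohol (6R,7S,8S) | CC(=O)OCC(COC(C)=O)=C[C@@H](O)[C@H](C(I)=C)[C@@H](OC(C)=O)CC(=C)C[Sn](CCCC)(CCCC)CCCC | intermediate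
18 | monocyclic trans α-methylene-γ-lactone allylstannane (6R,7R,8S) | CC(=O)OCC(COC(C)=O)=C[C@H]1OC(=O)C(=C)[C@@H]1[C@@H](OC(C)=O)CC(=C)C[Sn](CCCC)(CCCC)CCCC | intermediate
19 | CNP0183179.1 | C=C1CC(=O)C/C(COC(C)=O)=C/[C@H]2OC(=O)C(=C)[C@@H]2[C@@H](OC(C)=O)C1 | target

## Count and risks
Total steps: 11. Longest linear sequence: 8 steps (5 → 6 → 8 → 10 → 11 → 12 → 16 → 17 → 19).

**Step 11 (double carbonylative bicyclisation), most likely to fail.**
- Allylic acetates are reluctant partners in carbonylative Stille coupling.
- A ten-membered ring has to close.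
- The lactone acyl-Pd could be intercepted by the stannane.
- O8→O6 acetyl migration would lead to the 8,12-olide.
- Pd(0) can ionise the allylic lactone C–O bond.
- The anti π-allyl would give the C4=C5 isomer.

Fallback: it sets out from 10 (with 14) and comes back at 19. The two carbonylations are uncoupled and the carbocycle is closed at C8–C9 instead. Compound 10 alone is carbonylated (Pd(PPh3)4, K2CO3, CO 1 atm, THF, rt) to the lactone imide F1. LiAlH(OtBu)3 at −78 °C gives the lactone aldehyde F2, which is used crude and cold. An intermolecular carbonylative Stille coupling of F2 with excess 14 (Pd2(dba)3, P(2-furyl)3, LiCl, CO 3 atm) gives the keto allylstannane aldehyde F3. BF3·OEt2 at −78 °C under high dilution closes the ten-membered ring by intramolecular allylstannane–aldehyde addition to the C8 alcohol F4. Ac2O/pyridine then gives 19.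

**Step 9 (Keck allylation).** The aldehyde is α-branched and hindered. Its intrinsic bias (polar 1,3-anti induction, with the iodovinyl group acting as the large substituent) probably opposes the 8S product that the catalyst must deliver.

Fallback: it sets out from 12 (with 14) and comes back at 16. The substrate bias is used rather than fought. BF3·OEt2-promoted addition of 14 at −78 °C gives the (8R)-alcohol F5. A Mitsunobu reaction with acetic acid (PPh3, DIAD, AcOH) installs the acetate with inversion to give 16.

**Step 5 (aldol of the β-iodo dienolate).** The dienolate may lose iodide to give the allenoyl imide, or it may react at its γ-carbon.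

Fallback: it sets out from 5 and 7 and comes back at 10 (through 9). The elimination is turned into the entry point. Compound 5 is isomerised with aqueous K2CO3 to buta-2,3-dienoic acid F6, which is coupled with 7 (the enantiomer that delivers the drawn configuration of 10; DCC) to the N-allenoyl imide F7. TiCl4/Bu4NI at −78 °C adds iodide to the central allene carbon and generates dienolate 9 directly (halo-aldol mode), and 9 is trapped with 4 to give 10.

## Further compounds
F1 | step 11 | lactone imide (trans α-methylene-γ-lactone bearing the C8 acyl thiazolidinethione) | CC(=O)OCC(COC(C)=O)=C[C@H]1OC(=O)C(=C)[C@@H]1C(=O)N2C(Cc3ccccc3)CSC2=S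
F2 | step 11 | lactone aldehyde (C8 formyl) | CC(=O)OCC(COC(C)=O)=C[C@H]1OC(=O)C(=C)[C@@H]1C=O
F3 | step 11 | keto allylstannane aldehyde | CCCC[Sn](CCCC)(CCCC)CC(=C)CC(=O)C/C(COC(C)=O)=C/[C@H]1OC(=O)C(=C)[C@@H]1C=O
F4 | step 11 | C8 alcohol (8-deacetyl target) | C=C1CC(=O)C/C(COC(C)=O)=C/[C@H]2OC(=O)C(=C)[C@@H]2[C@@H](O)C1
F5 | step 9 | (8R)-alcohol (6R,7R,8R) | CC(=O)OCC(COC(C)=O)=C[C@@H](O[Si](CC)(CC)CC)[C@H](C(I)=C)[C@H](O)CC(=C)C[Sn](CCCC)(CCCC)CCCC
F6 | step 5 | buta-2,3-dienoic acid | C=C=CC(=O)O
F7 | step 5 | 4-benzyl-3-(buta-2,3-dienoyl)-1,3-thiazolidine-2-thione | C=C=CC(=O)N1C(Cc2ccccc2)CSC1=S
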